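**Plan**

Numbering: carbocycle C1–C10. The ether O joins C1 and C4 (oxolane O, C1–C4). C5=C6 is the enol-lactone alkene, C7=C11 the butenolide alkene, C12 the lactone C=O, C13 the CH2OAc carbon, C14/C15 the methyls on C10/C4. O8 carries the angelate and O10 is the free tertiary hydroxyl.
Cuts, in retrosynthetic order: O8–angeloyl and O13–acetyl; C5=C6 back to C5H2–C6H; C6–C7 together with O6–C12 (ten-membered ring and butenolide); C7–C11; C8–O8; C8–C9; last, O–C1 of the oxolane.
Enabling feature: the C4 ether oxygen lies three carbons from C1, and C1 is bonded to the C10 carbinol that bears C9 and C14. Oxolane C1–C4 plus a C9,C10-diol is therefore what a C4-hydroxy C1=C10 alkene with an allylic C9-OH gives on epoxidation and ring opening. Those ten carbons (C1–C6, C9, C10, C14, C15) are (S)-linalool.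
Forward: oxolane (step 2), a temporary C7–C10 γ-lactone formed with the C8–C9 bond (step 4), chain extension C7–C11 (step 9), ten-membered ring and butenolide together (step 13), ylidene (step 14), esters last.
Stereochemistry: C4 comes from (S)-linalool. C10 and C1 come from the tartrate-controlled epoxide (C1 by inversion). C8 comes from hydroxylation of the γ-lactone enolate anti to the oxolanyl group on C10. The C7=C11 geometry comes from a lithium-chelated enolate and the C5=C6 geometry from the ring. The Z-alkene of the angelate is bought with angelic acid.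

Key step: step 2

Assumption: (S)-(+)-linalool of high enantiomeric purity, methyl 3-hydroxypropanoate and angelic acid are taken as purchasable.
Remark: read literally, the SMILES string gives 1S,4S,8S,10R with C4 cis to C7 on C5=C6. C5 and C10 then leave the oxolane from opposite faces. It is assumed that the ten-membered ring can span them, so the ring is closed while C5 and C6 are still sp3.

**Step 1**
Reactants: 1 (S)-linalool
Product: 2 (2E,6S)-2,6-dimethylocta-2,7-diene-1,6-diol
Conditions: SeO2 (cat.), t-BuOOH, CH2Cl2, 0 °C to rt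
Reagents that add atoms: tert-butyl hydroperoxide, CC(C)(C)OO
Why: Selenium dioxide allylic oxidation (ene reaction followed by a [2,3]-sigmatropic shift) attacks the electron-rich trisubstituted alkene and, as is general for gem-dimethyl alkenes, oxidises the E-methyl group, so the E-allylic alcohol should form while the vinyl carbinol at C4 is left alone.

**Step 2**
Reactants: 2 (2E,6S)-2,6-dimethylocta-2,7-diene-1,6-diol
Product: 4 (2R)-2-[(2S,5S)-5-ethenyl-5-methyloxolan-2-yl]propane-1,2-diol, via epoxy alcohol 3 (not isolated)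
Conditions: Ti(OiPr)4 (1.0 equiv), D-(−)-diisopropyl tartrate (1.2 equiv), t-BuOOH, 4 Å MS, CH2Cl2, −20 °C, then rt
Reagents that add atoms: tert-butyl hydroperoxide, CC(C)(C)OO
Why: The C9 hydroxyl docks the alkene on the complex formed from Ti(OiPr)4 and the tartrate, which transfers the distal oxygen of bound t-BuOOH to one face of C1=C10 (Sharpless asymmetric epoxidation) and gives the (1R,10R)-epoxy alcohol 3. While 3 is still chelated to titanium through O9 and the epoxide oxygen, the C4 hydroxyl attacks C1 from the rear with cleavage of the C1–O bond, the closest known reactions being the Ti(OiPr)4-assisted C3-selective opening of 2,3-epoxy alcohols and the cyclisation of 6,7-epoxylinalool to the furanoid linalool oxides. The oxolane closes in the 5-exo-tet mode. C10 is set by the face of oxygen delivery, which D-(−)-tartrate dictates, and keeps that C–O bond, whereas C1 is set by the same face selection followed by stereospecific inversion, so that 1S,10R arises next to the untouched 4S centre with C5 and C10 trans on the ring. The step needs chemoselectivity, secured because the C4 vinyl carbinol, although allylic too, is a tertiary alcohol on a monosubstituted alkene and is epoxidised far more slowly than the trisubstituted alkene of the primary allylic alcohol. It also needs attack at C1 and not at C10, secured by the smaller ring, by chelation through O9 and by the inductive effect of the CH2OH group that disfavours positive charge at C10; a full equivalent of titanium is used because the diol product binds the metal.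

**Step 3**
Reactants: 4 (2R)-2-[(2S,5S)-5-ethenyl-5-methyloxolan-2-yl]propane-1,2-diol
Product: 6 (2S,5S)-2-ethenyl-2-methyl-5-[(2R)-2-methyloxiran-2-yl]oxolane, via primary tosylate 5 (not isolated)
Conditions: NaH, N-tosylimidazole, THF, 0 °C to rt
Reagents that add atoms: none
Why: Selective sulfonylation of the primary C9 alkoxide followed by intramolecular Williamson displacement by the C10 alkoxide is the standard diol-to-epoxide conversion, and because only the C9–O bond breaks the C10 configuration is retained.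

**Step 4**
Reactants: 6 (2S,5S)-2-ethenyl-2-methyl-5-[(2R)-2-methyloxiran-2-yl]oxolane; 7 acetic acid
Product: 9 (5R)-5-[(2S,5S)-5-ethenyl-5-methyloxolan-2-yl]-5-methyloxolan-2-one, via hydroxy acid 8 (not isolated)
Conditions: 7, LiN(iPr)2 (2 equiv), THF, 0 to 45 °C; add 6, 45 °C; then aq. HCl, rt
Reagents that add atoms: none
Why: The acetic acid dianion opens 2,2-disubstituted epoxides at the CH2 terminus by SN2 attack (C8–C9 bond), and the tertiary γ-hydroxy acid lactonises on acidification, which masks O10 and activates C7 in one five-membered ring without touching a stereocentre.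

**Step 5**
Reactants: 9 (5R)-5-[(2S,5S)-5-ethenyl-5-methyloxolan-2-yl]-5-methyloxolan-2-one
Product: 10 (3S,5R)-5-[(2S,5S)-5-ethenyl-5-methyloxolan-2-yl]-3-hydroxy-5-methyloxolan-2-one
Conditions: NaN(SiMe3)2, THF, −78 °C; 3-phenyl-2-(phenylsulfonyl)oxaziridine, −78 °C
Reagents that add atoms: 3-phenyl-2-(phenylsulfonyl)oxaziridine, O=S(=O)(c1ccccc1)N1OC1c1ccccc1
Why: Enolate hydroxylation with an N-sulfonyloxaziridine (Davis oxidation) should deliver oxygen to the face of the flat lactone enolate that is turned away from the bulky oxolanyl group on C10 and is cis to the C14 methyl, which is the 8S configuration, and the sodium enolate is chosen to suppress addition to the sulfonimine formed.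

**Step 6**
Reactants: 10 (3S,5R)-5-[(2S,5S)-5-ethenyl-5-methyloxolan-2-yl]-3-hydroxy-5-methyloxolan-2-one
Product: 11 (2S,4R)-4-[(2S,5S)-5-ethenyl-5-methyloxolan-2-yl]-2,4-dihydroxy-N-methoxy-N-methylpentanamide
Conditions: MeNH(OMe)·HCl, i-PrMgCl, THF, −20 to 0 °C
Reagents that add atoms: N,O-dimethylhydroxylamine hydrochloride, CNOC.Cl
Why: Aminolysis of the lactone by the chloromagnesium amide (Weinreb amide formation) opens the ring under conditions in which C8, held as its alkoxide, should not epimerise.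

**Step 7**
Reactants: 11 (2S,4R)-4-[(2S,5S)-5-ethenyl-5-methyloxolan-2-yl]-2,4-dihydroxy-N-methoxy-N-methylpentanamide
Product: 12 (2S,4R)-4-[(2S,5S)-5-ethenyl-5-methyloxolan-2-yl]-N-methoxy-N-methyl-2,4-bis(triethylsilyloxy)pentanamide
Conditions: Et3SiOTf, 2,6-lutidine, CH2Cl2, −78 to 0 °C (on crude 11)
Reagents that add atoms: triethylsilyl trifluoromethanesulfonate, CC[Si](CC)(CC)OS(=O)(=O)C(F)(F)F
Why: A silyl triflate with 2,6-lutidine silylates secondary and tertiary alcohols alike, and doing so at once forestalls relactonisation of the tertiary γ-hydroxy amide.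

**Step 8**
Reactants: 13 methyl 3-hydroxypropanoate
Product: 14 methyl 3-(tert-butyldimethylsilyloxy)propanoate
Conditions: t-BuMe2SiCl, imidazole, CH2Cl2, rt
Reagents that add atoms: tert-butyldimethylsilyl chloride, CC(C)(C)[Si](C)(C)Cl
Why: This is the standard silylation of a primary alcohol with a silyl chloride and imidazole.

**Step 9**
Reactants: 12 (2S,4R)-4-[(2S,5S)-5-ethenyl-5-methyloxolan-2-yl]-N-methoxy-N-methyl-2,4-bis(triethylsilyloxy)pentanamide; 14 methyl 3-(tert-butyldimethylsilyloxy)propanoate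
Product: 15 methyl (4S,6R)-2-[(tert-butyldimethylsilyloxy)methyl]-6-[(2S,5S)-5-ethenyl-5-methyloxolan-2-yl]-3-oxo-4,6-bis(triethylsilyloxy)heptanoate (C11 epimers)
Conditions: 14, LiN(iPr)2, THF, −78 °C; add 12, −78 to −40 °C
Reagents that add atoms: none
Why: Crossed Claisen-type acylation of an ester enolate by a Weinreb amide forms C7–C11, the chelated tetrahedral adduct blocks over-addition and enolisation towards C8, and the new C11 centre is of no consequence because it becomes sp2 in step 10.

**Step 10**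
Reactants: 15 methyl (4S,6R)-2-[(tert-butyldimethylsilyloxy)methyl]-6-[(2S,5S)-5-ethenyl-5-methyloxolan-2-yl]-3-oxo-4,6-bis(triethylsilyloxy)heptanoate
Product: 16 methyl (2Z,4S,6R)-2-[(tert-butyldimethylsilyloxy)methyl]-6-[(2S,5S)-5-ethenyl-5-methyloxolan-2-yl]-4,6-bis(triethylsilyloxy)-3-(trifluoromethylsulfonyloxy)hept-2-enoate
Conditions: LiN(SiMe3)2, Et2O, −78 °C; Tf2O, −78 to 0 °C
Reagents that add atoms: trifluoromethanesulfonic anhydride, O=S(=O)(OS(=O)(=O)C(F)(F)F)C(F)(F)F
Why: O-Sulfonylation of the lithium-chelated U-shaped enolate of a 2-substituted β-keto ester places the triflate cis to the ester (Z-enol triflate), and the far more acidic C11–H ensures that C8 is not deprotonated.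

**Step 11**
Reactants: 16 (Z)-enol triflate with the C5=C6 vinyl group
Product: 18 methyl (2Z,4S,6R)-2-[(tert-butyldimethylsilyloxy)methyl]-6-[(2S,5S)-5-(2-hydroxyethyl)-5-methyloxolan-2-yl]-4,6-bis(triethylsilyloxy)-3-(trifluoromethylsulfonyloxy)hept-2-enoate, via B-alkylborane 17 (not isolated)
Conditions: 9-BBN, THF, 0 °C to rt; then H2O2, aq. NaHCO3, 0 °C
Reagents that add atoms: hydrogen peroxide, OO
Why: In this hydroboration–oxidation 9-BBN places boron on the terminal C6 of the monosubstituted alkene and ignores the tetrasubstituted electron-poor C7=C11 alkene, the selectivity relied on in B-alkyl Suzuki sequences on substrates that carry alkenyl triflates, and buffered peroxide spares triflate and ester.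

**Step 12**
Reactants: 18 primary C6 alcohol
Product: 19 methyl (2Z,4S,6R)-2-[(tert-butyldimethylsilyloxy)methyl]-6-[(2S,5S)-5-methyl-5-(2-oxoethyl)oxolan-2-yl]-4,6-bis(triethylsilyloxy)-3-(trifluoromethylsulfonyloxy)hept-2-enoate
Conditions: Dess–Martin periodinane, CH2Cl2, 0 °C to rt
Reagents that add atoms: none
Why: Dess–Martin oxidation gives the aldehyde under nearly neutral conditions, which avoids β-elimination of the C4 ether oxygen.

**Step 13**
Reactants: 19 C6 aldehyde carrying the C7 enol triflate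
Product: 21 (1S,4S,8S,10R)-13-(tert-butyldimethylsilyloxy)-1,4-epoxy-8,10-bis(triethylsilyloxy)germacr-7(11)-en-12,6-olide (C6 epimers), via hydroxy ester 20 (not isolated)
Conditions: CrCl2 (excess), NiCl2 (cat.), DMF, rt, slow addition, ca. 1 mM
Reagents that add atoms: none
Why: In this intramolecular Nozaki–Hiyama–Kishi reaction zerovalent nickel inserts into the electron-poor alkenyl triflate with retention, transmetalation gives a trivalent alkenylchromium species that adds chemoselectively to the C6 aldehyde and closes the ten-membered carbocycle while C5 and C6 are sp3, the alkoxide cis to the ester lactonises to the butenolide, and the C6 configuration does not matter because C6 becomes sp2 in step 14.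

**Step 14**
Reactants: 21 butenolide (C6–H)
Product: 24 (1S,4S,5E,8S,10R)-13-(tert-butyldimethylsilyloxy)-1,4-epoxy-8,10-bis(triethylsilyloxy)germacra-5,7(11)-dien-12,6-olide, via silyloxyfuran 22 (not isolated), via bromobutenolide 23 (not isolated)
Conditions: t-BuMe2SiOTf, Et3N, CH2Cl2, 0 °C; NBS, −78 °C; DBU, −78 °C to rt
Reagents that add atoms: none
Why: Soft enolisation removes C6–H to give the aromatic 2-silyloxyfuran, such furans are brominated at their 5-position (C6), and dehydrobromination of the tertiary γ-bromobutenolide can only use a C5–H, a known route to γ-alkylidenebutenolides in which the ten-membered ring allows only the isomer with C4 and C7 cis, the required 5E geometry.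

**Step 15**
Reactants: 24 silyl-protected ylidene butenolide
Product: 25 (1S,4S,5E,8S,10R)-1,4-epoxy-8,10,13-trihydroxygermacra-5,7(11)-dien-12,6-olide
Conditions: HF·pyridine, pyridine, THF, 0 °C to rt
Reagents that add atoms: none
Why: Fluoride-driven cleavage of all three silyl ethers under buffered, weakly acidic conditions should leave the enol lactone intact.

**Step 16**
Reactants: 25 triol
Product: 26 (1S,4S,5E,8S,10R)-13-acetoxy-1,4-epoxy-8,10-dihydroxygermacra-5,7(11)-dien-12,6-olide
Conditions: Ac2O (1.1 equiv), pyridine, CH2Cl2, −20 °C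
Reagents that add atoms: acetic anhydride, CC(=O)OC(C)=O
Why: Kinetic acylation distinguishes the unhindered primary allylic C13 hydroxyl from the secondary C8 and tertiary C10 hydroxyls.

**Step 17**
Reactants: 26 13-acetate diol; 27 angelic acid
Product: 29 (1S,4S,5E,8S,10R)-13-acetoxy-8-angeloyloxy-1,4-epoxy-10-hydroxygermacra-5,7(11)-dien-12,6-olide (CNP0162854.1), via mixed anhydride 28 (not isolated)
Conditions: 27, 2,4,6-trichlorobenzoyl chloride, Et3N, toluene, rt; add 26, 80 °C
Reagents that add atoms: none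
Why: Yamaguchi-type esterification through the mixed anhydride without a nucleophilic catalyst is the established way to transfer the angeloyl group without isomerisation to the tiglate, and the tertiary C10 hydroxyl is too hindered to compete with O8.

**Compound list**

1 | (S)-linalool, (3S)-3,7-dimethylocta-1,6-dien-3-ol | CC(C)=CCC[C@@](C)(C=C)O | starting material
2 | (2E,6S)-2,6-dimethylocta-2,7-diene-1,6-diol | OC/C(C)=C/CC[C@@](C)(C=C)O | intermediate
3 | (3S)-5-[(2R,3R)-3-(hydroxymethyl)-3-methyloxiran-2-yl]-3-methylpent-1-en-3-ol | OC[C@@]1(C)O[C@@H]1CC[C@@](C)(C=C)O | intermediate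
4 | (2R)-2-[(2S,5S)-5-ethenyl-5-methyloxolan-2-yl]propane-1,2-diol | OC[C@@](C)(O)[C@@H]1CC[C@@](C)(C=C)O1 | intermediate
5 | (2R)-2-[(2S,5S)-5-ethenyl-5-methyloxolan-2-yl]-2-hydroxypropyl 4-methylbenzenesulfonate | Cc1ccc(cc1)S(=O)(=O)OC[C@@](C)(O)[C@@H]1CC[C@@](C)(C=C)O1 | intermediate
6 | (2S,5S)-2-ethenyl-2-methyl-5-[(2R)-2-methyloxiran-2-yl]oxolane | C1[C@@](C)(O1)[C@@H]2CC[C@@](C)(C=C)O2 | intermediate
7 | acetic acid | CC(=O)O | starting material
8 | (4R)-4-[(2S,5S)-5-ethenyl-5-methyloxolan-2-yl]-4-hydroxypentanoic acid | OC(=O)CC[C@@](C)(O)[C@@H]1CC[C@@](C)(C=C)O1 | intermediate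
9 | (5R)-5-[(2S,5S)-5-ethenyl-5-methyloxolan-2-yl]-5-methyloxolan-2-one | O=C1CC[C@@](C)(O1)[C@@H]2CC[C@@](C)(C=C)O2 | intermediate
10 | (3S,5R)-5-[(2S,5S)-5-ethenyl-5-methyloxolan-2-yl]-3-hydroxy-5-methyloxolan-2-one | O=C1[C@@H](O)C[C@@](C)(O1)[C@@H]2CC[C@@](C)(C=C)O2 | intermediate
11 | (2S,4R)-4-[(2S,5S)-5-ethenyl-5-methyloxolan-2-yl]-2,4-dihydroxy-N-methoxy-N-methylpentanamide | CON(C)C(=O)[C@@H](O)C[C@@](C)(O)[C@@H]1CC[C@@](C)(C=C)O1 | intermediate
12 | (2S,4R)-4-[(2S,5S)-5-ethenyl-5-methyloxolan-2-yl]-N-methoxy-N-methyl-2,4-bis(triethylsilyloxy)pentanamide | CON(C)C(=O)[C@@H](O[Si](CC)(CC)CC)C[C@@](C)(O[Si](CC)(CC)CC)[C@@H]1CC[C@@](C)(C=C)O1 | intermediate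
13 | methyl 3-hydroxypropanoate | COC(=O)CCO | starting material
14 | methyl 3-(tert-butyldimethylsilyloxy)propanoate | COC(=O)CCO[Si](C)(C)C(C)(C)C | intermediate
15 | methyl (4S,6R)-2-[(tert-butyldimethylsilyloxy)methyl]-6-[(2S,5S)-5-ethenyl-5-methyloxolan-2-yl]-3-oxo-4,6-bis(triethylsilyloxy)heptanoate, C11 (heptanoate C2) epimers | COC(=O)C(CO[Si](C)(C)C(C)(C)C)C(=O)[C@@H](O[Si](CC)(CC)CC)C[C@@](C)(O[Si](CC)(CC)CC)[C@@H]1CC[C@@](C)(C=C)O1 | intermediate
16 | methyl (2Z,4S,6R)-2-[(tert-butyldimethylsilyloxy)methyl]-6-[(2S,5S)-5-ethenyl-5-methyloxolan-2-yl]-4,6-bis(triethylsilyloxy)-3-(trifluoromethylsulfonyloxy)hept-2-enoate | COC(=O)/C(CO[Si](C)(C)C(C)(C)C)=C(\OS(=O)(=O)C(F)(F)F)[C@@H](O[Si](CC)(CC)CC)C[C@@](C)(O[Si](CC)(CC)CC)[C@@H]1CC[C@@](C)(C=C)O1 | intermediate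
17 | B-alkyl-9-borabicyclo[3.3.1]nonane from 16 (boron on C6, rest as in 16) | COC(=O)/C(CO[Si](C)(C)C(C)(C)C)=C(\OS(=O)(=O)C(F)(F)F)[C@@H](O[Si](CC)(CC)CC)C[C@@](C)(O[Si](CC)(CC)CC)[C@@H]1CC[C@@](C)(CCB2C3CCCC2CCC3)O1 | intermediate
18 | methyl (2Z,4S,6R)-2-[(tert-butyldimethylsilyloxy)methyl]-6-[(2S,5S)-5-(2-hydroxyethyl)-5-methyloxolan-2-yl]-4,6-bis(triethylsilyloxy)-3-(trifluoromethylsulfonyloxy)hept-2-enoate | COC(=O)/C(CO[Si](C)(C)C(C)(C)C)=C(\OS(=O)(=O)C(F)(F)F)[C@@H](O[Si](CC)(CC)CC)C[C@@](C)(O[Si](CC)(CC)CC)[C@@H]1CC[C@@](C)(CCO)O1 | intermediate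
19 | methyl (2Z,4S,6R)-2-[(tert-butyldimethylsilyloxy)methyl]-6-[(2S,5S)-5-methyl-5-(2-oxoethyl)oxolan-2-yl]-4,6-bis(triethylsilyloxy)-3-(trifluoromethylsulfonyloxy)hept-2-enoate | COC(=O)/C(CO[Si](C)(C)C(C)(C)C)=C(\OS(=O)(=O)C(F)(F)F)[C@@H](O[Si](CC)(CC)CC)C[C@@](C)(O[Si](CC)(CC)CC)[C@@H]1CC[C@@](C)(CC=O)O1 | intermediate
20 | ten-membered hydroxy ester: C6 carbinol (epimers), exocyclic C7=C11 with CO2Me cis to C6 and CH2OTBS cis to C8, O8 and O10 as TES ethers, 1S,4S,8S,10R | CC[Si](CC)(CC)O[C@H]1C[C@@](C)(O[Si](CC)(CC)CC)[C@@H]2CC[C@@](C)(CC(O)/C1=C(/CO[Si](C)(C)C(C)(C)C)C(=O)OC)O2 | intermediate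
21 | (1S,4S,8S,10R)-13-(tert-butyldimethylsilyloxy)-1,4-epoxy-8,10-bis(triethylsilyloxy)germacr-7(11)-en-12,6-olide, C6 epimers | CC[Si](CC)(CC)O[C@H]1C[C@@](C)(O[Si](CC)(CC)CC)[C@@H]2CC[C@@](C)(CC3OC(=O)C(CO[Si](C)(C)C(C)(C)C)=C31)O2 | intermediate
22 | 2-(tert-butyldimethylsilyloxy)furan from 21 (furan atoms O, C6, C7, C11, C12; rest as in 21) | CC[Si](CC)(CC)O[C@H]1C[C@@](C)(O[Si](CC)(CC)CC)[C@@H]2CC[C@@](C)(Cc3oc(O[Si](C)(C)C(C)(C)C)c(CO[Si](C)(C)C(C)(C)C)c31)O2 | intermediate
23 | 6-bromo derivative of 21 (C6 configuration open) | CC[Si](CC)(CC)O[C@H]1C[C@@](C)(O[Si](CC)(CC)CC)[C@@H]2CC[C@@](C)(CC3(Br)OC(=O)C(CO[Si](C)(C)C(C)(C)C)=C31)O2 | intermediate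
24 | (1S,4S,5E,8S,10R)-13-(tert-butyldimethylsilyloxy)-1,4-epoxy-8,10-bis(triethylsilyloxy)germacra-5,7(11)-dien-12,6-olide | CC[Si](CC)(CC)O[C@H]1C[C@@](C)(O[Si](CC)(CC)CC)[C@@H]2CC[C@@](C)(/C=C3/OC(=O)C(CO[Si](C)(C)C(C)(C)C)=C31)O2 | intermediate
25 | (1S,4S,5E,8S,10R)-1,4-epoxy-8,10,13-trihydroxygermacra-5,7(11)-dien-12,6-olide | O[C@H]1C[C@@](C)(O)[C@@H]2CC[C@@](C)(/C=C3/OC(=O)C(CO)=C31)O2 | intermediate
26 | (1S,4S,5E,8S,10R)-13-acetoxy-1,4-epoxy-8,10-dihydroxygermacra-5,7(11)-dien-12,6-olide | O[C@H]1C[C@@](C)(O)[C@@H]2CC[C@@](C)(/C=C3/OC(=O)C(COC(C)=O)=C31)O2 | intermediate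
27 | angelic acid, (2Z)-2-methylbut-2-enoic acid | C/C=C(/C)C(=O)O | starting material
28 | (2Z)-2-methylbut-2-enoic 2,4,6-trichlorobenzoic anhydride | C/C=C(/C)C(=O)OC(=O)c1c(Cl)cc(Cl)cc1Cl | intermediate
29 | (1S,4S,5E,8S,10R)-13-acetoxy-8-[(2Z)-2-methylbut-2-enoyloxy]-1,4-epoxy-10-hydroxygermacra-5,7(11)-dien-12,6-olide (CNP0162854.1) | C/C=C(/C)C(=O)O[C@H]1C[C@@](C)(O)[C@@H]2CC[C@@](C)(/C=C3/OC(=O)C(COC(C)=O)=C31)O2 | target

**Step count**

Total steps: 17. Longest linear sequence: 16 steps (1–7 and 9–17) from (S)-linalool.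

**Steps most likely to fail**

1. **Step 13 (ring closure).** The two arms leave the oxolane from opposite faces. Intramolecular addition may therefore be outrun by intermolecular coupling or by protonation of the alkenylchromium species.

2. **Step 14 (ylidene formation).** On enolisation towards C6, vinylogous expulsion of the C13 silyloxy group may compete with bromination. The ionised bromide may also be captured by adventitious water instead of losing a C5 proton.
   - Fallback: put a much better leaving group on C5 before the ring is closed.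
   - Setting out from 16, dihydroxylation of the vinyl group (OsO4 cat., N-methylmorpholine N-oxide) gives the C5,C6-diol F1.
   - TEMPO with PhI(OAc)2 oxidises only the primary hydroxyl, giving the α-hydroxy aldehyde F2.
   - CrCl2/NiCl2 closure with lactonisation gives the 5-hydroxy butenolide F3.
   - MsCl/Et3N gives the C5 mesylate F4.
   - DBU then induces β-elimination of methanesulfonic acid across C5–C6, the standard aldol-type route to γ-alkylidenebutenolides. This is convergent for all C5/C6 isomers and returns to the route at 24.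

3. **Step 9 (C7–C11 bond).** The hindered α-silyloxy amide may need warming, and the enolate of 14 may then lose silanolate by β-elimination faster than it is acylated.
   - Fallback: replace the acylation by an aldol addition and oxidation, so that the enolate meets a fast electrophile at −78 °C.
   - Setting out from 12, iBu2AlH (THF, −78 °C) gives the α-silyloxy aldehyde F5.
   - The lithium enolate of 14 adds at −78 °C to give the aldol F6 as a stereoisomer mixture at C7 and C11.
   - Dess–Martin oxidation returns to the route at 15.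

**Further compounds**

F1 | step 14 | C5,C6-diol from 16 (C5 epimers) | COC(=O)/C(CO[Si](C)(C)C(C)(C)C)=C(\OS(=O)(=O)C(F)(F)F)[C@@H](O[Si](CC)(CC)CC)C[C@@](C)(O[Si](CC)(CC)CC)[C@@H]1CC[C@@](C)(C(O)CO)O1
F2 | step 14 | 5-hydroxy C6 aldehyde (C5 epimers) | COC(=O)/C(CO[Si](C)(C)C(C)(C)C)=C(\OS(=O)(=O)C(F)(F)F)[C@@H](O[Si](CC)(CC)CC)C[C@@](C)(O[Si](CC)(CC)CC)[C@@H]1CC[C@@](C)(C(O)C=O)O1
F3 | step 14 | 5-hydroxy derivative of 21 (C5 and C6 isomers) | CC[Si](CC)(CC)O[C@H]1C[C@@](C)(O[Si](CC)(CC)CC)[C@@H]2CC[C@@](C)(C(O)C3OC(=O)C(CO[Si](C)(C)C(C)(C)C)=C31)O2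
F4 | step 14 | C5 methanesulfonate of F3 | CC[Si](CC)(CC)O[C@H]1C[C@@](C)(O[Si](CC)(CC)CC)[C@@H]2CC[C@@](C)(C(OS(C)(=O)=O)C3OC(=O)C(CO[Si](C)(C)C(C)(C)C)=C31)O2
F5 | step 9 | (2S,4R)-4-[(2S,5S)-5-ethenyl-5-methyloxolan-2-yl]-2,4-bis(triethylsilyloxy)pentanal | O=C[C@@H](O[Si](CC)(CC)CC)C[C@@](C)(O[Si](CC)(CC)CC)[C@@H]1CC[C@@](C)(C=C)O1
F6 | step 9 | 3-hydroxy analogue of 15 (C7 and C11 isomers) | COC(=O)C(CO[Si](C)(C)C(C)(C)C)C(O)[C@@H](O[Si](CC)(CC)CC)C[C@@](C)(O[Si](CC)(CC)CC)[C@@H]1CC[C@@](C)(C=C)O1
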